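**Retrosynthetic overview**
1. The enal is made last by allylic oxidation. The C3 isovalerate comes from acylation of a trans-2-(3-hydroxyprop-1-en-2-yl)-2,3-dihydrobenzofuran-3-ol.
2. Only one ring is formed, the dihydrofuran ring. It is closed after the key step by intramolecular aryl–O coupling of the C2 hydroxyl onto an ortho bromide, with retention at C2 and C3. The benzene ring is bought.
3. The C2–C3 bond and both ring stereocentres come from an L-proline-catalysed intermolecular anti aldol of aryl aldehyde 10 with 2,2-dimethyl-1,3-dioxan-5-one 11. The dioxanone carbonyl is then methylenated and its CH2O arm becomes the aldehyde.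
4. Aldehyde 10 comes from 2-bromo-5-iodobenzaldehyde by I/Mg exchange and Weinreb acylation, CBS reduction (side-chain centre) and esterification with (R)-2-methylbutanoic acid.

Assumption: 2-bromo-5-iodobenzaldehyde (1) and enantiopure (R)-2-methylbutanoic acid (8) are taken as inexpensive catalogue compounds.

**Route**

Step 1
Reactants: 1 2-bromo-5-iodobenzaldehyde
Product: 2 2-(2-bromo-5-iodophenyl)-1,3-dioxolane
Conditions: ethylene glycol (3 equiv), p-toluenesulfonic acid monohydrate (5 mol %), toluene, reflux, Dean–Stark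
Reagents that add atoms: ethylene glycol, OCCO
Why: Acid-catalysed acetalisation with azeotropic removal of water masks the aldehyde for the Grignard and borane steps.

Step 2
Reactants: 2 2-(2-bromo-5-iodophenyl)-1,3-dioxolane; 3 N-methoxy-N-methylacetamide
Product: 6 1-[4-bromo-3-(1,3-dioxolan-2-yl)phenyl]ethan-1-one, via arylmagnesium chloride 4 (not isolated), via chelated magnesium hemiaminal alkoxide 5 (not isolated)
Conditions: iPrMgCl·LiCl (1.1 equiv), THF, −30 °C, 1 h; then 3 (1.3 equiv), −30 °C to rt; aq. NH4Cl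
Reagents that add atoms: none
Why: Iodine–magnesium exchange is much faster at C–I than at C–Br, and the Weinreb ketone synthesis stops at the chelated tetrahedral adduct, so only the methyl ketone forms.

Step 3
Reactants: 6 1-[4-bromo-3-(1,3-dioxolan-2-yl)phenyl]ethan-1-one
Product: 7 (1R)-1-[4-bromo-3-(1,3-dioxolan-2-yl)phenyl]ethan-1-ol
Conditions: (S)-2-methyl-CBS-oxazaborolidine (C18H20BNO, 10 mol %), BH3·SMe2 (0.7 equiv), THF, −20 °C; MeOH quench
Reagents that add atoms: none
Why: Corey–Bakshi–Shibata reduction, in which the (S)-oxazaborolidine turns aryl methyl ketones into the (R)-carbinols (typically ≥95% ee) and sets the side-chain stereocentre, while acetal and aryl bromide are inert to borane.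

Step 4
Reactants: 7 (1R)-1-[4-bromo-3-(1,3-dioxolan-2-yl)phenyl]ethan-1-ol; 8 (2R)-2-methylbutanoic acid
Product: 9 (1R)-1-[4-bromo-3-(1,3-dioxolan-2-yl)phenyl]ethyl (2R)-2-methylbutanoate
Conditions: N,N'-dicyclohexylcarbodiimide (1.3 equiv), 4-(dimethylamino)pyridine (10 mol %), CH2Cl2, 0 °C to rt
Reagents that add atoms: none
Why: Steglich esterification acylates the alcohol oxygen, so the carbinol centre is retained, and the non-activated α-centre of the acid does not epimerise under these conditions.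

Step 5
Reactants: 9 (1R)-1-[4-bromo-3-(1,3-dioxolan-2-yl)phenyl]ethyl (2R)-2-methylbutanoate
Product: 10 (1R)-1-(4-bromo-3-formylphenyl)ethyl (2R)-2-methylbutanoate
Conditions: 1 M HCl, THF, rt
Reagents that add atoms: water, O
Why: Acid-catalysed acetal hydrolysis cleaves the aryl dioxolane much faster than the hindered secondary ester, whose benzylic carbon is not activated towards ionisation at this stage.

Step 6
Reactants: 10 (1R)-1-(4-bromo-3-formylphenyl)ethyl (2R)-2-methylbutanoate; 11 2,2-dimethyl-1,3-dioxan-5-one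
Product: 12 (1R)-1-{4-bromo-3-[(S)-[(4S)-2,2-dimethyl-5-oxo-1,3-dioxan-4-yl](hydroxy)methyl]phenyl}ethyl (2R)-2-methylbutanoate
Conditions: L-proline (30 mol %), 11 (3 equiv), DMF, 4 °C, 3–5 d
Reagents that add atoms: none
Why: Proline-catalysed direct intermolecular aldol (enamine catalysis), in which the ring-locked (E)-enamine attacks the Re face of the aldehyde through the carboxylic-acid-bridged chair transition state and so sets both new centres as the anti (4S,1'S) aldol.

Step 7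
Reactants: 12 (1R)-1-{4-bromo-3-[(S)-[(4S)-2,2-dimethyl-5-oxo-1,3-dioxan-4-yl](hydroxy)methyl]phenyl}ethyl (2R)-2-methylbutanoate
Product: 13 (1R)-1-{4-bromo-3-[(S)-[(tert-butyldimethylsilyl)oxy][(4S)-2,2-dimethyl-5-oxo-1,3-dioxan-4-yl]methyl]phenyl}ethyl (2R)-2-methylbutanoate
Conditions: TBSOTf (1.5 equiv), 2,6-lutidine (3 equiv), CH2Cl2, −78 °C
Reagents that add atoms: tert-butyldimethylsilyl triflate, CC(C)(C)[Si](C)(C)OS(=O)(=O)C(F)(F)F
Why: Low-temperature O-silylation with a hindered base caps the aldol hydroxyl before retro-aldol or epimerisation can occur, so both centres are kept.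

Step 8
Reactants: 13 (1R)-1-{4-bromo-3-[(S)-[(tert-butyldimethylsilyl)oxy][(4S)-2,2-dimethyl-5-oxo-1,3-dioxan-4-yl]methyl]phenyl}ethyl (2R)-2-methylbutanoate
Product: 14 (1R)-1-{4-bromo-3-[(S)-[(tert-butyldimethylsilyl)oxy][(4R)-2,2-dimethyl-5-methylidene-1,3-dioxan-4-yl]methyl]phenyl}ethyl (2R)-2-methylbutanoate
Conditions: Ph3PCH3Br (2.0 equiv), KOtBu (1.9 equiv), THF, 0 °C; then 13, −78 to 0 °C
Reagents that add atoms: methyltriphenylphosphonium bromide, C[P+](c1ccccc1)(c1ccccc1)c1ccccc1.[Br-]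
Why: Wittig methylenation with the ylide pre-formed from excess phosphonium salt converts the ketone into the exocyclic alkene faster than it enolises, so the oxygenated centre keeps its configuration (its descriptor becomes R only through the priority rules) and the ester is untouched.

Step 9
Reactants: 14 (1R)-1-{4-bromo-3-[(S)-[(tert-butyldimethylsilyl)oxy][(4R)-2,2-dimethyl-5-methylidene-1,3-dioxan-4-yl]methyl]phenyl}ethyl (2R)-2-methylbutanoate
Product: 15 (1R)-1-{4-bromo-3-[(1S,2R)-1-[(tert-butyldimethylsilyl)oxy]-2-hydroxy-3-(hydroxymethyl)but-3-en-1-yl]phenyl}ethyl (2R)-2-methylbutanoate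
Conditions: pyridinium p-toluenesulfonate (20 mol %), MeOH, rt
Reagents that add atoms: none
Why: Mild acid-catalysed transacetalisation to methanol removes the six-membered acetonide while the secondary silyl ether and the ester survive.

Step 10
Reactants: 15 (1R)-1-{4-bromo-3-[(1S,2R)-1-[(tert-butyldimethylsilyl)oxy]-2-hydroxy-3-(hydroxymethyl)but-3-en-1-yl]phenyl}ethyl (2R)-2-methylbutanoate
Product: 16 (1R)-1-[(2R,3S)-3-[(tert-butyldimethylsilyl)oxy]-2-(3-hydroxyprop-1-en-2-yl)-2,3-dihydro-1-benzofuran-5-yl]ethyl (2R)-2-methylbutanoate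
Conditions: CuI (10 mol %), 3,4,7,8-tetramethyl-1,10-phenanthroline (20 mol %), Cs2CO3 (2 equiv), toluene (0.05 M), 100 °C
Reagents that add atoms: none
Why: Copper-catalysed intramolecular Ullmann-type O-arylation closes the five-membered ring through the secondary hydroxyl (the primary one could only give a seven-membered ring) and forms only the aryl–oxygen bond, so C2 and C3 are retained and the ring is trans.

Step 11
Reactants: 16 (1R)-1-[(2R,3S)-3-[(tert-butyldimethylsilyl)oxy]-2-(3-hydroxyprop-1-en-2-yl)-2,3-dihydro-1-benzofuran-5-yl]ethyl (2R)-2-methylbutanoate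
Product: 17 (1R)-1-[(2R,3S)-3-hydroxy-2-(3-hydroxyprop-1-en-2-yl)-2,3-dihydro-1-benzofuran-5-yl]ethyl (2R)-2-methylbutanoate
Conditions: Bu4NF (1.5 equiv), AcOH (1.5 equiv), THF, 0 °C to rt
Reagents that add atoms: none
Why: Buffered fluoride desilylation frees the C3 hydroxyl without base-induced ester cleavage or acid-induced dehydration to the benzofuran, and it also converges any silyl-migrated isomer from step 10 onto the same diol.

Step 12
Reactants: 17 (1R)-1-[(2R,3S)-3-hydroxy-2-(3-hydroxyprop-1-en-2-yl)-2,3-dihydro-1-benzofuran-5-yl]ethyl (2R)-2-methylbutanoate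
Product: 18 (1R)-1-[(2R,3S)-2-{3-[(tert-butyldimethylsilyl)oxy]prop-1-en-2-yl}-3-hydroxy-2,3-dihydro-1-benzofuran-5-yl]ethyl (2R)-2-methylbutanoate
Conditions: TBSCl (1.1 equiv), imidazole (2 equiv), CH2Cl2, 0 °C
Reagents that add atoms: tert-butyldimethylsilyl chloride, CC(C)(C)[Si](C)(C)Cl
Why: Sterically controlled silylation takes the primary allylic hydroxyl far faster than the hindered secondary benzylic one.

Step 13
Reactants: 18 (1R)-1-[(2R,3S)-2-{3-[(tert-butyldimethylsilyl)oxy]prop-1-en-2-yl}-3-hydroxy-2,3-dihydro-1-benzofuran-5-yl]ethyl (2R)-2-methylbutanoate; 19 3-methylbutanoic anhydride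
Product: 20 (2R,3S)-2-{3-[(tert-butyldimethylsilyl)oxy]prop-1-en-2-yl}-5-[(1R)-1-{[(2R)-2-methylbutanoyl]oxy}ethyl]-2,3-dihydro-1-benzofuran-3-yl 3-methylbutanoate
Conditions: 19 (2 equiv), pyridine (4 equiv), 4-(dimethylamino)pyridine (10 mol %), CH2Cl2, 0 °C to rt
Reagents that add atoms: none
Why: Nucleophile-catalysed O-acylation installs the isovalerate with retention at C3, and it is done before the nucleophile-sensitive enal exists.

Step 14
Reactants: 20 (2R,3S)-2-{3-[(tert-butyldimethylsilyl)oxy]prop-1-en-2-yl}-5-[(1R)-1-{[(2R)-2-methylbutanoyl]oxy}ethyl]-2,3-dihydro-1-benzofuran-3-yl 3-methylbutanoate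
Product: 21 (2R,3S)-2-(3-hydroxyprop-1-en-2-yl)-5-[(1R)-1-{[(2R)-2-methylbutanoyl]oxy}ethyl]-2,3-dihydro-1-benzofuran-3-yl 3-methylbutanoate
Conditions: HF·pyridine, pyridine, THF, 0 °C to rt
Reagents that add atoms: none
Why: Pyridine-buffered HF desilylation cleaves the primary allylic silyl ether under conditions too mild to ionise the benzylic esters or to move an acyl group.

Step 15
Reactants: 21 (2R,3S)-2-(3-hydroxyprop-1-en-2-yl)-5-[(1R)-1-{[(2R)-2-methylbutanoyl]oxy}ethyl]-2,3-dihydro-1-benzofuran-3-yl 3-methylbutanoate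
Product: 22 (2R,3S)-5-[(1R)-1-{[(2R)-2-methylbutanoyl]oxy}ethyl]-2-(3-oxoprop-1-en-2-yl)-2,3-dihydro-1-benzofuran-3-yl 3-methylbutanoate
Conditions: activated MnO2 (20 equiv), CH2Cl2, rt
Reagents that add atoms: none
Why: Neutral heterogeneous allylic oxidation with MnO2 stops at the α-methylene aldehyde and touches neither the esters nor any stereocentre, so the sensitive enal appears only in the last step.

**Compound list**
1 | 2-bromo-5-iodobenzaldehyde | O=Cc1cc(I)ccc1Br | starting material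
2 | 2-(2-bromo-5-iodophenyl)-1,3-dioxolane | Brc1ccc(I)cc1C1OCCO1 | intermediate
3 | N-methoxy-N-methylacetamide | CC(=O)N(C)OC | starting material
4 | [4-bromo-3-(1,3-dioxolan-2-yl)phenyl]magnesium chloride (formed in the flask) | Cl[Mg]c1ccc(Br)c(C2OCCO2)c1 | intermediate
5 | chloromagnesium 1-[4-bromo-3-(1,3-dioxolan-2-yl)phenyl]-1-[methoxy(methyl)amino]ethan-1-olate (chelated tetrahedral adduct, racemic, formed in the flask) | CON(C)C(C)(O[Mg]Cl)c1ccc(Br)c(C2OCCO2)c1 | intermediate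
6 | 1-[4-bromo-3-(1,3-dioxolan-2-yl)phenyl]ethan-1-one | CC(=O)c1ccc(Br)c(C2OCCO2)c1 | intermediate
7 | (1R)-1-[4-bromo-3-(1,3-dioxolan-2-yl)phenyl]ethan-1-ol | C[C@@H](O)c1ccc(Br)c(C2OCCO2)c1 | intermediate
8 | (2R)-2-methylbutanoic acid | CC[C@@H](C)C(=O)O | starting material
9 | (1R)-1-[4-bromo-3-(1,3-dioxolan-2-yl)phenyl]ethyl (2R)-2-methylbutanoate | CC[C@@H](C)C(=O)O[C@H](C)c1ccc(Br)c(C2OCCO2)c1 | intermediate
10 | (1R)-1-(4-bromo-3-formylphenyl)ethyl (2R)-2-methylbutanoate | CC[C@@H](C)C(=O)O[C@H](C)c1ccc(Br)c(C=O)c1 | intermediate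
11 | 2,2-dimethyl-1,3-dioxan-5-one | CC1(C)OCC(=O)CO1 | starting material
12 | (1R)-1-{4-bromo-3-[(S)-[(4S)-2,2-dimethyl-5-oxo-1,3-dioxan-4-yl](hydroxy)methyl]phenyl}ethyl (2R)-2-methylbutanoate (anti aldol) | CC[C@@H](C)C(=O)O[C@H](C)c1ccc(Br)c([C@H](O)[C@@H]2OC(C)(C)OCC2=O)c1 | intermediate
13 | (1R)-1-{4-bromo-3-[(S)-[(tert-butyldimethylsilyl)oxy][(4S)-2,2-dimethyl-5-oxo-1,3-dioxan-4-yl]methyl]phenyl}ethyl (2R)-2-methylbutanoate | CC[C@@H](C)C(=O)O[C@H](C)c1ccc(Br)c([C@H](O[Si](C)(C)C(C)(C)C)[C@@H]2OC(C)(C)OCC2=O)c1 | intermediate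
14 | (1R)-1-{4-bromo-3-[(S)-[(tert-butyldimethylsilyl)oxy][(4R)-2,2-dimethyl-5-methylidene-1,3-dioxan-4-yl]methyl]phenyl}ethyl (2R)-2-methylbutanoate | CC[C@@H](C)C(=O)O[C@H](C)c1ccc(Br)c([C@H](O[Si](C)(C)C(C)(C)C)[C@@H]2OC(C)(C)OCC2=C)c1 | intermediate
15 | (1R)-1-{4-bromo-3-[(1S,2R)-1-[(tert-butyldimethylsilyl)oxy]-2-hydroxy-3-(hydroxymethyl)but-3-en-1-yl]phenyl}ethyl (2R)-2-methylbutanoate | CC[C@@H](C)C(=O)O[C@H](C)c1ccc(Br)c([C@H](O[Si](C)(C)C(C)(C)C)[C@H](O)C(=C)CO)c1 | intermediate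
16 | (1R)-1-[(2R,3S)-3-[(tert-butyldimethylsilyl)oxy]-2-(3-hydroxyprop-1-en-2-yl)-2,3-dihydro-1-benzofuran-5-yl]ethyl (2R)-2-methylbutanoate | C=C(CO)[C@H]1Oc2ccc([C@@H](C)OC(=O)[C@H](C)CC)cc2[C@@H]1O[Si](C)(C)C(C)(C)C | intermediate
17 | (1R)-1-[(2R,3S)-3-hydroxy-2-(3-hydroxyprop-1-en-2-yl)-2,3-dihydro-1-benzofuran-5-yl]ethyl (2R)-2-methylbutanoate | C=C(CO)[C@H]1Oc2ccc([C@@H](C)OC(=O)[C@H](C)CC)cc2[C@@H]1O | intermediate
18 | (1R)-1-[(2R,3S)-2-{3-[(tert-butyldimethylsilyl)oxy]prop-1-en-2-yl}-3-hydroxy-2,3-dihydro-1-benzofuran-5-yl]ethyl (2R)-2-methylbutanoate | C=C(CO[Si](C)(C)C(C)(C)C)[C@H]1Oc2ccc([C@@H](C)OC(=O)[C@H](C)CC)cc2[C@@H]1O | intermediate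
19 | 3-methylbutanoic anhydride (isovaleric anhydride) | CC(C)CC(=O)OC(=O)CC(C)C | starting material
20 | (2R,3S)-2-{3-[(tert-butyldimethylsilyl)oxy]prop-1-en-2-yl}-5-[(1R)-1-{[(2R)-2-methylbutanoyl]oxy}ethyl]-2,3-dihydro-1-benzofuran-3-yl 3-methylbutanoate | C=C(CO[Si](C)(C)C(C)(C)C)[C@H]1Oc2ccc([C@@H](C)OC(=O)[C@H](C)CC)cc2[C@@H]1OC(=O)CC(C)C | intermediate
21 | (2R,3S)-2-(3-hydroxyprop-1-en-2-yl)-5-[(1R)-1-{[(2R)-2-methylbutanoyl]oxy}ethyl]-2,3-dihydro-1-benzofuran-3-yl 3-methylbutanoate | C=C(CO)[C@H]1Oc2ccc([C@@H](C)OC(=O)[C@H](C)CC)cc2[C@@H]1OC(=O)CC(C)C | intermediate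
22 | (2R,3S)-5-[(1R)-1-{[(2R)-2-methylbutanoyl]oxy}ethyl]-2-(3-oxoprop-1-en-2-yl)-2,3-dihydro-1-benzofuran-3-yl 3-methylbutanoate (CNP0154159.1) | C=C(C=O)[C@H]1Oc2ccc([C@@H](C)OC(=O)[C@H](C)CC)cc2[C@@H]1OC(=O)CC(C)C | target

**Totals**
Total step count: 15. Longest linear sequence: 15 steps (1 to 22).

**Steps most likely to fail, with fallbacks**

Step 6 (aldol). Aromatic aldehydes can give modest anti/syn and facial selectivity in the proline reaction of 11. The fallback sets out from 10 and 11 and gives up catalyst control. Ketone 11 is enolised with dicyclohexylboron chloride (C6H11)2BCl and Et3N in Et2O at −78 °C to the dicyclohexylboron enolate F1. Addition of 10 through a closed Zimmerman–Traxler transition state of the ring-locked (E)-enolate gives only anti products, the (4S,1'S) boron aldolate F2 and the (4R,1'R) boron aldolate F3. These form in about equal amounts, because the remote side-chain centre exerts no control. Work-up with pH 7 buffer and methanol releases 12 and the (4R,1'R) anti aldol F4, which are separated by preparative HPLC (if necessary after silylation). The fallback comes back to the route at 12, with at most half of the material.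

Step 8 (Wittig methylenation). The ketone is flanked by two oxygenated carbons and a β-silyloxy group, so enolisation, epimerisation at C4 or β-elimination may compete. The fallback sets out from 13 and replaces the ylide by a two-stage Peterson olefination. The non-basic cerium reagent from Me3SiCH2MgCl and anhydrous CeCl3 (THF, −78 °C) adds to the carbonyl to give the β-hydroxysilane F5, as a mixture at the new carbinol carbon, which is of no consequence. Its potassium alkoxide (KH, THF, 0 °C) then undergoes syn-elimination of trimethylsilanolate. The fallback comes back at 14.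

Step 10 (ring closure). The free primary hydroxyl may be arylated intermolecularly, the silyl group may wander, or the hindered secondary alkoxide may close slowly. The fallback sets out from 15 and changes to a substrate with a single free hydroxyl and to palladium catalysis. TBSCl and imidazole (CH2Cl2, 0 °C) give the bis-silyl ether F6. Buchwald-type intramolecular etherification (Pd(OAc)2, 2-(di-tert-butylphosphino)-1,1'-binaphthyl, Cs2CO3, toluene, 70 °C) then gives the bis-silylated dihydrobenzofuran F7. Bu4NF/AcOH removes both silyl groups. The fallback comes back at 17, replacing steps 10 and 11.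

**Further compounds**
F1 | step 6 | 5-[(dicyclohexylboranyl)oxy]-2,2-dimethyl-4H-1,3-dioxine (boron enolate of 11) | CC1(C)OCC(OB(C2CCCCC2)C2CCCCC2)=CO1
F2 | step 6 | (1R)-1-{4-bromo-3-[(S)-[(dicyclohexylboranyl)oxy][(4S)-2,2-dimethyl-5-oxo-1,3-dioxan-4-yl]methyl]phenyl}ethyl (2R)-2-methylbutanoate | CC[C@@H](C)C(=O)O[C@H](C)c1ccc(Br)c([C@H](OB(C2CCCCC2)C2CCCCC2)[C@@H]2OC(C)(C)OCC2=O)c1
F3 | step 6 | (1R)-1-{4-bromo-3-[(R)-[(dicyclohexylboranyl)oxy][(4R)-2,2-dimethyl-5-oxo-1,3-dioxan-4-yl]methyl]phenyl}ethyl (2R)-2-methylbutanoate | CC[C@@H](C)C(=O)O[C@H](C)c1ccc(Br)c([C@@H](OB(C2CCCCC2)C2CCCCC2)[C@H]2OC(C)(C)OCC2=O)c1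
F4 | step 6 | (1R)-1-{4-bromo-3-[(R)-[(4R)-2,2-dimethyl-5-oxo-1,3-dioxan-4-yl](hydroxy)methyl]phenyl}ethyl (2R)-2-methylbutanoate | CC[C@@H](C)C(=O)O[C@H](C)c1ccc(Br)c([C@@H](O)[C@H]2OC(C)(C)OCC2=O)c1
F5 | step 8 | (1R)-1-{4-bromo-3-[(S)-[(tert-butyldimethylsilyl)oxy][(4S)-5-hydroxy-2,2-dimethyl-5-[(trimethylsilyl)methyl]-1,3-dioxan-4-yl]methyl]phenyl}ethyl (2R)-2-methylbutanoate (both C5 epimers) | CC[C@@H](C)C(=O)O[C@H](C)c1ccc(Br)c([C@H](O[Si](C)(C)C(C)(C)C)[C@@H]2OC(C)(C)OCC2(O)C[Si](C)(C)C)c1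
F6 | step 10 | (1R)-1-{4-bromo-3-[(1S,2R)-1-[(tert-butyldimethylsilyl)oxy]-3-{[(tert-butyldimethylsilyl)oxy]methyl}-2-hydroxybut-3-en-1-yl]phenyl}ethyl (2R)-2-methylbutanoate | CC[C@@H](C)C(=O)O[C@H](C)c1ccc(Br)c([C@H](O[Si](C)(C)C(C)(C)C)[C@H](O)C(=C)CO[Si](C)(C)C(C)(C)C)c1
F7 | step 10 | (1R)-1-[(2R,3S)-3-[(tert-butyldimethylsilyl)oxy]-2-{3-[(tert-butyldimethylsilyl)oxy]prop-1-en-2-yl}-2,3-dihydro-1-benzofuran-5-yl]ethyl (2R)-2-methylbutanoate | C=C(CO[Si](C)(C)C(C)(C)C)[C@H]1Oc2ccc([C@@H](C)OC(=O)[C@H](C)CC)cc2[C@@H]1O[Si](C)(C)C(C)(C)C
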